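The numbers in the tables come from a simulation for an exercise, noise included.

The last readings of the two earlier runs stood at 5.00 h, but eta, beta and theta, the flasks I handed over, were to be read at 8.0 h, so I had to reckon past the readings.

| flask | electrophile | nucleophile | remark | time |
|---|---|---|---|---|
| ash | 0.15 M | 1 equiv | run made earlier |  |
| oak | 0.050 M | 1 equiv | run made earlier |  |
| eta | 0.10 M | 1.00 equiv |  | 8.0 h |
| beta | 0.10 M | 1.50 equiv |  | 8.0 h |
| theta | 0.10 M | 2.20 equiv |  | 8.0 h |

| run | time / h | electrophile / % | target / % |
|---|---|---|---|
| ash | 0.417 | 42.9 | 53.9 |
| ash | 0.667 | 40.8 | 57.8 |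
| ash | 0.833 | 40.1 | 59.5 |
| ash | 1.33 | 36.0 | 61.1 |
| ash | 2.00 | 29.0 | 66.4 |
| ash | 3.00 | 25.3 | 72.5 |
| ash | 5.00 | 17.8 | 78.9 |
| oak | 0.417 | 45.5 | 51.7 |
| oak | 0.667 | 45.0 | 55.7 |
| oak | 0.833 | 41.8 | 55.1 |
| oak | 1.33 | 40.7 | 57.3 |
| oak | 2.00 | 36.9 | 60.3 |
| oak | 3.00 | 34.1 | 63.5 |
| oak | 5.00 | 31.2 | 69.2 |

(standard deviation of a reading: 1 percentage point)



- part of the electrophile that has reacted at the end, eta
- part of the electrophile that has reacted at the end, beta
- part of the electrophile that has reacted at the end, theta
- what raising the equivalents of nucleophile from its lowest to its highest value here does to the part of the electrophile that has reacted (changes below 5 percentage points count as none) (it rises / it falls / no change)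

At both concentrations a large burst came before the first reading, and I asked my successor not to judge a flask by that first sample, since the electrophile kept creeping down afterwards. I took the burst as given and reckoned the slow correction. Its measure is the tail constant: the rise per hour of one over the fraction of electrophile left, divided by the starting concentration, which averaged 4.59 L mol⁻¹ h⁻¹ over ash and oak. Run back to zero time, the two lines left 48.2 % of the electrophile, a burst of about half. For eta I therefore expected 17.4 % left at 8.0 h. I reckoned no figure of my own for beta or theta.

The forecast, holding that “the tail is cleanly second order”, gave 82.5 % for eta, 96 % for beta and 99.5 % for theta, and for the trend, it rises.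

The flasks gave 83.8 %, 97.8 % and >99.9 %: it rises, by 16 percentage points.

    electrophile + nucleophile → acid set free + target (k = 0.150 L mol⁻¹ s⁻¹)
    nucleophile + acid set free ⇌ protonated nucleophile, settled at all times (K = 17000 L mol⁻¹)
    nucleophile + target → over-reaction product (k = 0.00580 L mol⁻¹ s⁻¹)
    crystals ⇌ acid set free, rate k4*(cs4 - [acid set free]) while solid is left; crystals form when [acid set free] > cs4 (solubility = 4.70 mM, k = 0.00360 s⁻¹)

Eta held 16 % electrophile against the 17.4 % from the tail constant. The rise from eta to theta came from the equivalents of nucleophile: theta set back to eta's equivalents reached 83.8 % instead of >99.9 %. Counting one nucleophile parked as protonated nucleophile for each one reacted, I let the burst consume 0.5 of the nucleophile charge, passed the parked rest to the tail, and ran the tail constant on a flask like eta with 0.600 equiv of nucleophile; this gave 44.4 % electrophile left, and that flask, its limiting reagent nucleophile down to 0.047 % of its charge, held 43 % of the electrophile.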